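All constants stand for no real mixture; the result is computed.

Slowness in these flasks belongs to the substrate: its opening to the intermediate has a half-life of 10.7 s, much longer than the 0.15 s and 0.25 s that capture by the second and first nucleophile take on the intermediate at the amounts charged in beta.

common to all: substrate 0.14 M; time 30 s
- theta: first nucleophile 0.252 M; second nucleophile 0.0840 M (fed, over 12 s); all else is in the flask from the start; the feed brings no volume worth counting
- gamma: first nucleophile 0.252 M (in portions, 4, over 12 s); second nucleophile 0.0840 M; first portion at the start, last at 12 s
- beta: first nucleophile 0.252 M; second nucleophile 0.0840 M; everything together at the start
- epsilon: first nucleophile 0.252 M (fed, over 12 s); second nucleophile 0.0840 M; all else is in the flask from the start; the feed brings no volume worth counting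

1. the flask that comes out highest in share of target in target plus other capture product, or "all alike" when all lie within 1.5 percentage points (theta / gamma / beta / epsilon / all alike)
2. share of target in target plus other capture product at the end, theta
3. share of target in target plus other capture product at the end, gamma
4. share of target in target plus other capture product at the end, beta
5. share of target in target plus other capture product at the end, epsilon

- where a step has two of a species, its rate is k times that concentration squared, and two are used at each turn
- run time (theta): 30 s

    2 second nucleophile → homo dimer (k1 = 0.052 M⁻¹ s⁻¹)
    substrate → intermediate (k2 = 0.065 s⁻¹)
    first nucleophile + intermediate → target (k3 = 11 M⁻¹ s⁻¹)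
    intermediate → solvolysis product (k4 = 0.18 s⁻¹)
    target ⇌ isomer of the product (K5 = 0.39, k5 = 0.080 s⁻¹)
    second nucleophile + intermediate → other capture product (k6 = 54 M⁻¹ s⁻¹)
    first nucleophile ⇌ dormant form (K7 = 0.41, k7 = 1.3 s⁻¹)

What does that gap give you? The opening is the rate-limiting step, and each intermediate, once made, meets the mixture of that moment. Each capture is then pseudo-first-order in the intermediate.

So which number do you carry? The capture ratio: the rate of capture by the second nucleophile over the rate of capture by the free first nucleophile, the inverse of a selectivity factor. With the dormant form at equilibrium, the free part of the first nucleophile is 70.9%, so at the full charges, as in beta once the dormant form has formed, the ratio is 2.31.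

But the question counts target, and target passes into its isomer. True. At equilibrium target keeps 71.9% of the pair, so the share made at a given ratio is that part divided by that part plus the ratio. For beta at the full charges this gives 23.7%.

And the feeds? Take 6.00 s and count nothing as consumed. Theta then holds half its second nucleophile, and its ratio is 1.16. Epsilon holds half its first nucleophile, and its ratio is 4.62. Gamma follows epsilon in 4 steps.

Where is this weak? Consumption. The second nucleophile is charged at less than the substrate, so its use pulls the ratio down as the run goes on. My reckoning stops there: I commit to theta highest, then beta, with gamma and epsilon close together, and I give no end shares.

The forecast names theta and gives end shares of 45.8% for theta, 32.6% for gamma, 37.2% for beta and 32.2% for epsilon, in its words: “Slow feed of the second nucleophile wins.” Where I give an order, it gives figures.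

The simulation puts theta highest, with 44.9% for theta, 32.7% for gamma, 37.4% for beta and 32.5% for epsilon.

In epsilon the capture ratio stands at 0.38 after 30.0 s, lower than the 2.31 reckoned for the full charges, with 14% of the second nucleophile left, while the other capture product stands at 49.1% of the substrate charged against 31.8% for target and isomer together. The neighbour of epsilon charged with 0.021 M of second nucleophile has a ratio at full charges of 0.577, lower than 2.31, and ends with 1.12% of its second nucleophile left and a share of 74.9%.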